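A direct plan would take the whole chain from the chiral pool: methanolysis of the lactonic sophorolipid diacetate A1 would give methyl (9Z,17S)-17-hydroxyoctadec-9-enoate A2, which would acylate the trianion of methyl 3,5-dioxohexanoate A3 to triketo ester A4; aldol closure would give resorcylate A5, and hydrolysis to acid A6 and decarboxylation would finish.
Its weakest steps would be the Claisen acylation of a trianion by an unactivated hydroxy ester (large excess of base, competing proton transfer), the cyclisation of A4, in which one aldol mode would have to beat pyrone and acylphloroglucinol formation, and the final hydrolysis and decarboxylation, which would add length only to remove a carbon that the ring does not keep.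

The new route makes the benzene ring last, from a four-membered ring. The 1,3,5 pattern of the target (oxygen on C1 and C3, the chain on C5, hydrogen on C2, C4 and C6) is exactly what a Danheiser benzannulation writes: a 3-alkylcyclobutenone that already carries the complete (8Z,16S) chain opens to a vinylketene, adds ethoxyethyne and recloses. One thermal operation forms the ring bonds C1–C2 and C3–C4, closes C1–C6 and delivers the arene at its final oxidation level, with no regiochemical choice and no carboxyl carbon. Polyanion acylation, polyketone cyclisation and decarboxylation thus have no counterpart; the chain is built from (S)-propylene oxide by alkyne chemistry.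

Key step: step 7

Assumption: 3-ethoxycyclobut-2-en-1-one and ethoxyethyne (solution in hexanes) are taken as purchased; the former would otherwise be one step from the latter and ketene.

Step 1
Reactants: 1 (S)-propylene oxide ((2S)-2-methyloxirane); 2 hept-1-yne
Product: 4 (2S)-dec-4-yn-2-ol, via lithium heptynide 3 (not isolated)
Conditions: 2, n-BuLi, THF, −78 °C; BF3·OEt2, −78 °C; then 1; aq. NH4Cl
Reagents that add atoms: none
Why: Epoxide alkynylation (Yamaguchi–Hirao conditions), in which the acetylide opens the BF3-activated epoxide by SN2 attack at the unsubstituted carbon, so that no bond to the stereocentre is broken and the (S) configuration of 1 is carried into 4.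

Step 2
Reactants: 4 (2S)-dec-4-yn-2-ol
Product: 5 (2S)-dec-9-yn-2-ol
Conditions: KH (4 equiv), H2N(CH2)3NH2, 0 °C → rt; H2O
Reagents that add atoms: none
Why: Alkyne zipper isomerisation with potassium 3-aminopropylamide, in which the triple bond walks through propargyl and allenyl anions to the chain end remote from the alkoxide and is held there as the acetylide; C2 bears the alkoxide and no acidic hydrogen, so the (S) centre should not be scrambled.

Step 3
Reactants: 5 (2S)-dec-9-yn-2-ol
Product: 6 (9S)-9-(methoxymethoxy)dec-1-yne
Conditions: MOMCl, i-Pr2NEt, CH2Cl2, 0 °C → rt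
Reagents that add atoms: chloromethyl methyl ether, COCCl
Why: O-Alkylation of the alcohol by an α-chloro ether (methoxymethyl ether formation), which forms the new bond at the acetal carbon and leaves the stereocentre untouched; the acetal should withstand the organolithium, hydrogenation, Grignard and brief cold aqueous acid steps that follow.

Step 4
Reactants: 6 (9S)-9-(methoxymethoxy)dec-1-yne; 7 1,7-dibromoheptane
Product: 9 (16S)-1-bromo-16-(methoxymethoxy)heptadec-8-yne, via lithium acetylide 8 (not isolated)
Conditions: 6, n-BuLi, THF, −78 °C; DMPU; 7 (3 equiv), −78 °C → rt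
Reagents that add atoms: none
Why: SN2 alkylation of a lithium acetylide by a primary bromide, in which the excess of the dibromide should suppress double alkylation.

Step 5
Reactants: 9 (16S)-1-bromo-16-(methoxymethoxy)heptadec-8-yne
Product: 10 (8Z,16S)-1-bromo-16-(methoxymethoxy)heptadec-8-ene
Conditions: H2 (1 atm), Pd/CaCO3 poisoned with Pb(OAc)2 (Lindlar catalyst), quinoline, EtOAc, rt
Reagents that add atoms: none
Why: Lindlar semihydrogenation, in which both hydrogens are delivered syn from the poisoned palladium surface to set the Z-alkene, while the primary C–Br bond and the acetal should not be reduced.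

Step 6
Reactants: 10 (8Z,16S)-1-bromo-16-(methoxymethoxy)heptadec-8-ene; 11 3-ethoxycyclobut-2-en-1-one
Product: 14 3-[(8Z,16S)-16-(methoxymethoxy)heptadec-8-en-1-yl]cyclobut-2-en-1-one, via Grignard reagent 12 (not isolated), via magnesium alkoxide 13 (not isolated)
Conditions: 10, Mg, THF, 45 °C; add to 11 (1.2 equiv), THF, −78 → 0 °C; 1 M HCl, 0 °C, 20 min
Reagents that add atoms: water, O
Why: Grignard 1,2-addition to a vinylogous ester followed by acid-promoted allylic transposition (Stork–Danheiser type): ionisation of the tertiary carbinol of 13 is assisted by the ethoxy group, water adds at the ethoxy-bearing carbon and ethanol is lost, so that the carbonyl moves and the chain ends on C3 of the new cyclobutenone; the carbinol centre of 13 disappears, and the brief cold acid should spare the acetal and the Z-alkene.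

Step 7
Reactants: 14 3-[(8Z,16S)-16-(methoxymethoxy)heptadec-8-en-1-yl]cyclobut-2-en-1-one; 15 ethoxyethyne
Product: 20 3-ethoxy-5-[(8Z,16S)-16-(methoxymethoxy)heptadec-8-en-1-yl]phenol, via vinylketene 16 (not isolated), via vinylcyclobutenone 17 (not isolated), via dienylketene 18 (not isolated), via cyclohexadienone 19 (not isolated)
Conditions: 15 (2.5 equiv), toluene, 80 °C, sealed tube, 16 h; evaporate excess 15; toluene, 110 °C, 2 h
Reagents that add atoms: none
Why: Danheiser benzannulation: thermal conrotatory 4π ring opening of 14 gives vinylketene 16, whose ketene C=C adds ethoxyethyne in a regiospecific [2+2] cycloaddition (the nucleophilic CH terminus of the ynol ether bonds to the ketene carbonyl carbon) to give 17; a second 4π opening gives dienylketene 18, which closes the six-membered ring by thermal disrotatory 6π electrocyclisation between the ketene carbon and the terminal CH2 to give dienone 19, and tautomerisation gives phenol 20. The closest known reaction type is the benzannulation of 3-alkylcyclobutenones with alkoxyacetylenes to monoethers of 5-alkylresorcinols. No stereocentre is formed, and the (S) centre, the acetal and the Z-alkene are remote spectators under neutral thermal conditions. The step needs the ynol ether to win over the isolated Z-alkene as ketenophile and the [2+2] regiochemistry to place OEt meta to OH; the strong polarisation of ethoxyethyne should secure both, since unactivated 1,2-dialkylalkenes add to vinylketenes far more slowly. An excess of 15 should keep 16 from being captured by the phenol as it forms, and the excess is removed before the final heating because ethoxyethyne loses ethylene above about 100 °C.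

Step 8
Reactants: 20 3-ethoxy-5-[(8Z,16S)-16-(methoxymethoxy)heptadec-8-en-1-yl]phenol
Product: 23 Hansfordiol E (5-[(8Z,16S)-16-hydroxyheptadec-8-en-1-yl]benzene-1,3-diol), via lithium phenoxide 21 (not isolated), via iodomethyl ether 22 (not isolated)
Conditions: n-BuLi (1.0 equiv), toluene, −78 → 0 °C; 9-iodo-9-borabicyclo[3.3.1]nonane (9-I-9-BBN, 1 M in hexanes, 4 equiv), 0 °C → rt; aq. NaHCO3; SiO2
Reagents that add atoms: none
Why: Ether and acetal cleavage by a B-iodoborane: the phenol is first taken to its lithium salt so that B–O bond formation gives LiI and no HI in the flask, the boron reagent then opens the acetal to an α-iodo ether and cleaves the aryl ethyl ether by SN2 attack of iodide on the ethyl carbon, and bicarbonate work-up releases the three hydroxyls; no bond to C16 is broken, so the (S) configuration is kept, and the reagent has no B–H bond and should leave the isolated Z-alkene untouched.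

Compound list
1 | (S)-propylene oxide, (2S)-2-methyloxirane | C[C@H]1CO1 | starting material
2 | hept-1-yne | C#CCCCCC | starting material
3 | lithium hept-1-yn-1-ide | [Li]C#CCCCCC | intermediate
4 | (2S)-dec-4-yn-2-ol | C[C@H](O)CC#CCCCCC | intermediate
5 | (2S)-dec-9-yn-2-ol | C[C@H](O)CCCCCCC#C | intermediate
6 | (9S)-9-(methoxymethoxy)dec-1-yne | C[C@H](OCOC)CCCCCCC#C | intermediate
7 | 1,7-dibromoheptane | BrCCCCCCCBr | starting material
8 | lithium (9S)-9-(methoxymethoxy)dec-1-yn-1-ide | C[C@H](OCOC)CCCCCCC#C[Li] | intermediate
9 | (16S)-1-bromo-16-(methoxymethoxy)heptadec-8-yne | C[C@H](OCOC)CCCCCCC#CCCCCCCCBr | intermediate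
10 | (8Z,16S)-1-bromo-16-(methoxymethoxy)heptadec-8-ene | C[C@H](OCOC)CCCCCC/C=C\CCCCCCCBr | intermediate
11 | 3-ethoxycyclobut-2-en-1-one | CCOC1=CC(=O)C1 | starting material
12 | [(8Z,16S)-16-(methoxymethoxy)heptadec-8-en-1-yl]magnesium bromide | C[C@H](OCOC)CCCCCC/C=C\CCCCCCC[Mg]Br | intermediate
13 | bromomagnesium 3-ethoxy-1-[(8Z,16S)-16-(methoxymethoxy)heptadec-8-en-1-yl]cyclobut-2-en-1-olate (either configuration at C1) | C[C@H](OCOC)CCCCCC/C=C\CCCCCCCC1(O[Mg]Br)C=C(OCC)C1 | intermediate
14 | 3-[(8Z,16S)-16-(methoxymethoxy)heptadec-8-en-1-yl]cyclobut-2-en-1-one | C[C@H](OCOC)CCCCCC/C=C\CCCCCCCC1=CC(=O)C1 | intermediate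
15 | ethoxyethyne (ethoxyacetylene) | CCOC#C | starting material
16 | 3-[(8Z,16S)-16-(methoxymethoxy)heptadec-8-en-1-yl]buta-1,3-dien-1-one (vinylketene) | C[C@H](OCOC)CCCCCC/C=C\CCCCCCCC(=C)C=C=O | intermediate
17 | 3-ethoxy-4-[(10Z,18S)-18-(methoxymethoxy)nonadeca-1,10-dien-2-yl]cyclobut-2-en-1-one (either configuration at C4) | C[C@H](OCOC)CCCCCC/C=C\CCCCCCCC(=C)C1C(=O)C=C1OCC | intermediate
18 | (3E)-3-ethoxy-5-[(8Z,16S)-16-(methoxymethoxy)heptadec-8-en-1-yl]hexa-1,3,5-trien-1-one (dienylketene) | C[C@H](OCOC)CCCCCC/C=C\CCCCCCCC(=C)/C=C(OCC)\C=C=O | intermediate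
19 | 3-ethoxy-5-[(8Z,16S)-16-(methoxymethoxy)heptadec-8-en-1-yl]cyclohexa-2,4-dien-1-one | C[C@H](OCOC)CCCCCC/C=C\CCCCCCCC1=CC(OCC)=CC(=O)C1 | intermediate
20 | 3-ethoxy-5-[(8Z,16S)-16-(methoxymethoxy)heptadec-8-en-1-yl]phenol | C[C@H](OCOC)CCCCCC/C=C\CCCCCCCc1cc(O)cc(OCC)c1 | intermediate
21 | lithium 3-ethoxy-5-[(8Z,16S)-16-(methoxymethoxy)heptadec-8-en-1-yl]phenolate | C[C@H](OCOC)CCCCCC/C=C\CCCCCCCc1cc([O-])cc(OCC)c1.[Li+] | intermediate
22 | 5-[(8Z,16S)-16-(iodomethoxy)heptadec-8-en-1-yl]-1,3-phenylene bis(9-borabicyclo[3.3.1]nonan-9-yl) diether | C[C@H](OCI)CCCCCC/C=C\CCCCCCCc1cc(OB2C3CCCC2CCC3)cc(OB2C3CCCC2CCC3)c1 | intermediate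
23 | Hansfordiol E, 5-[(8Z,16S)-16-hydroxyheptadec-8-en-1-yl]benzene-1,3-diol | C[C@H](O)CCCCCC/C=C\CCCCCCCc1cc(O)cc(O)c1 | target

Total steps: 8. Longest linear sequence: 8 steps, from (S)-propylene oxide 1.

Steps most likely to fail

Step 7. The vinylketene may be intercepted by the phenol that accumulates (aryl ester formation), or the volatile ynol ether may escape or fragment before the [2+2] step, so that the cascade stalls at low conversion. Fallback, setting out from bromide 10: insertion of zinc (Zn dust, LiCl, THF, 50 °C) would give the alkylzinc bromide F1. Negishi coupling (Pd(OAc)2, SPhos, THF, rt) with 1-bromo-3,5-bis(methoxymethoxy)benzene F2, made from commercial 5-bromobenzene-1,3-diol with MOMCl and i-Pr2NEt, would give the tris(methoxymethyl) ether F3. HCl in MeOH at 50 °C would remove the three acetals and come back to the route at its end, compound 23. The arene would then be bought and not made; this detour would also stand in for steps 6 and 8.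

Step 6. Proton transfer from the four-membered vinylogous ester to the Grignard reagent, or acid-induced cleavage of the strained ring during the transposition, may erode the cyclobutenone. Fallback, setting out from bromide 10 through its Grignard reagent 12: NiCl2-catalysed substitution at the vinylic C–O bond of diketene (THF, −20 °C) would give the 3-methylidene acid F4. 1-Chloro-N,N,2-trimethylprop-1-en-1-amine (CH2Cl2, 0 °C) would convert it into the acid chloride F5. Slow addition of F5 to Et3N and ethoxyethyne 15 in toluene at 80 °C would generate vinylketene 16 by 1,2-dehydrochlorination, and the cascade would come back to the route at phenol 20.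

Step 8. Cleavage of the aryl ethyl ether may be slow on a ring that already bears an O–B group, and any HI that escapes neutralisation may isomerise or add to the Z-alkene. Fallback, setting out from phenol 20: MOMCl and i-Pr2NEt would give the bis(methoxymethyl) ethyl ether F6. NaSEt in degassed DMF at 150 °C would remove the ethyl group by SN2 attack, now with a simple mono-phenoxide as leaving group, to give phenol F7. HCl in MeOH at 50 °C would remove both acetals and come back to the route at compound 23.

Further compounds
F1 | step 7 | [(8Z,16S)-16-(methoxymethoxy)heptadec-8-en-1-yl]zinc bromide | C[C@H](OCOC)CCCCCC/C=C\CCCCCCC[Zn]Br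
F2 | step 7 | 1-bromo-3,5-bis(methoxymethoxy)benzene | COCOc1cc(Br)cc(OCOC)c1
F3 | step 7 | 1,3-bis(methoxymethoxy)-5-[(8Z,16S)-16-(methoxymethoxy)heptadec-8-en-1-yl]benzene | C[C@H](OCOC)CCCCCC/C=C\CCCCCCCc1cc(OCOC)cc(OCOC)c1
F4 | step 6 | (11Z,19S)-19-(methoxymethoxy)-3-methylideneicos-11-enoic acid | C[C@H](OCOC)CCCCCC/C=C\CCCCCCCC(=C)CC(=O)O
F5 | step 6 | (11Z,19S)-19-(methoxymethoxy)-3-methylideneicos-11-enoyl chloride | C[C@H](OCOC)CCCCCC/C=C\CCCCCCCC(=C)CC(=O)Cl
F6 | step 8 | 1-ethoxy-3-(methoxymethoxy)-5-[(8Z,16S)-16-(methoxymethoxy)heptadec-8-en-1-yl]benzene | C[C@H](OCOC)CCCCCC/C=C\CCCCCCCc1cc(OCOC)cc(OCC)c1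
F7 | step 8 | 3-(methoxymethoxy)-5-[(8Z,16S)-16-(methoxymethoxy)heptadec-8-en-1-yl]phenol | C[C@H](OCOC)CCCCCC/C=C\CCCCCCCc1cc(OCOC)cc(O)c1
A1 | direct plan | diacetylated lactonic sophorolipid (17-L-sophorosyloxy-cis-9-octadecenoic acid 1',4''-lactone 6',6''-diacetate) | C[C@H](O[C@@H]1O[C@H](COC(C)=O)[C@@H](O)[C@H](O)[C@H]1O[C@@H]2O[C@H](COC(C)=O)[C@@H](O3)[C@H](O)[C@H]2O)CCCCCC/C=C\CCCCCCCC3=O
A2 | direct plan | methyl (9Z,17S)-17-hydroxyoctadec-9-enoate | C[C@H](O)CCCCCC/C=C\CCCCCCCC(=O)OC
A3 | direct plan | methyl 3,5-dioxohexanoate | CC(=O)CC(=O)CC(=O)OC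
A4 | direct plan | methyl (15Z,23S)-23-hydroxy-3,5,7-trioxotetracos-15-enoate | C[C@H](O)CCCCCC/C=C\CCCCCCCC(=O)CC(=O)CC(=O)CC(=O)OC
A5 | direct plan | methyl 2,4-dihydroxy-6-[(8Z,16S)-16-hydroxyheptadec-8-en-1-yl]benzoate | C[C@H](O)CCCCCC/C=C\CCCCCCCc1cc(O)cc(O)c1C(=O)OC
A6 | direct plan | 2,4-dihydroxy-6-[(8Z,16S)-16-hydroxyheptadec-8-en-1-yl]benzoic acid | C[C@H](O)CCCCCC/C=C\CCCCCCCc1cc(O)cc(O)c1C(=O)O
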